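## Retrosynthetic overview

1. Target 27 ⇒ oxidative, enantioselective ring expansion of spiro-1,3-benzodioxole 25: a 1,2-aryloxy shift from C3 to C4 with MeOH capture, which forms the 1,4-dioxane ring and both stereocentres last.
2. 25 ⇒ ketalisation of diosphenol 12 (northern phenanthrenone half) with catechol 24 (southern phenanthrenetriol half).
3. Ring C of each half ⇒ acyloin closure of a 3,4-disubstituted 1-naphthol diester, then oxidation to the dione (12) or to the aromatic catechol (24).
4. Rings A + B of each half ⇒ rhodium-catalysed C–H annulation of an o-cresol-derived aroyl sulfoxonium ylide with an unsymmetrical hex-3-ynedioate.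
5. Order of ring formation: ring A (o-cresol) → ring B (annulation) → ring C (acyloin) → dioxane ring (ring expansion).

Assumption: the sense of induction of the chiral acid in step 19 cannot be predicted with certainty; the route is written for the enantiomer of the acid that gives 27, as judged from the first run.

Locants C1–C10a refer to the phenanthrene numbering of the northern half, primed locants to the southern half. In 27 the configuration is (3S,4S): cis-fused dioxane, O2′ on ketal carbon C3, O3′ on C4, with OMe and H4 on the same face.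

## Route

**Step 1**
Reactants: 1 o-cresol
Product: 2 2-methylanisole
Conditions: MeI, K2CO3, acetone, reflux
Reagents that add atoms: iodomethane CI
Why: Williamson O-methylation of the phenoxide (SN2).

**Step 2**
Reactants: 2 2-methylanisole
Product: 4 2-(dimethyl(oxo)-λ6-sulfanylidene)-1-(4-methoxy-3-methylphenyl)ethan-1-one, via 4-methoxy-3-methylbenzoyl chloride 3 (not isolated)
Conditions: (COCl)2, AlCl3, CH2Cl2, 0 °C; ice quench, dry, concentrate; crude 3 added to Me3S(O)I/KOtBu (3 equiv), THF, reflux then 0 °C → rt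
Reagents that add atoms: oxalyl chloride O=C(Cl)C(Cl)=O; trimethylsulfoxonium iodide C[S+](C)(C)=O.[I-]
Why: Friedel–Crafts chlorocarbonylation para to OMe (loss of CO), then C-acylation of dimethylsulfoxonium methylide by the aroyl chloride.

**Step 3**
Reactants: 5 methyl isobutyrate
Product: 7 methyl 2,2-dimethyl-3-oxopropanoate, via lithium enolate of methyl isobutyrate 6 (not isolated)
Conditions: LiN(iPr)2, THF, −78 °C; HCO2Et, −78 → 0 °C; aq NH4Cl
Reagents that add atoms: ethyl formate CCOC=O
Why: crossed Claisen formylation of the preformed ester enolate; the product is non-enolisable and cannot react further.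

**Step 4**
Reactants: 7 methyl 2,2-dimethyl-3-oxopropanoate
Product: 8 methyl 2,2-dimethylbut-3-ynoate
Conditions: Me3SiCHN2, n-BuLi, THF, −78 °C → rt; aq NH4Cl
Reagents that add atoms: (trimethylsilyl)diazomethane C[Si](C)(C)C=[N+]=[N-]
Why: Colvin homologation (addition to the aldehyde, Peterson-type loss of silanolate, loss of N2 and 1,2-hydride shift of the alkylidene carbene); the aldehyde reacts in preference to the hindered ester.

**Step 5**
Reactants: 8 methyl 2,2-dimethylbut-3-ynoate
Product: 9 dimethyl 2,2-dimethylhex-3-ynedioate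
Conditions: N2CHCO2Me, CuI (copper monoiodide, 5 mol%), MeCN, rt
Reagents that add atoms: methyl diazoacetate COC(=O)C=[N+]=[N-]
Why: copper-catalysed coupling of a terminal alkyne with a diazoester (copper acetylide/carbene migratory insertion) gives the 3-alkynoate without base, so no allene isomerisation.

**Step 6**
Reactants: 4 2-(dimethyl(oxo)-λ6-sulfanylidene)-1-(4-methoxy-3-methylphenyl)ethan-1-one; 9 dimethyl 2,2-dimethylhex-3-ynedioate
Product: 10 methyl 2-[4-hydroxy-7-methoxy-1-(2-methoxy-2-oxoethyl)-6-methylnaphthalen-2-yl]-2-methylpropanoate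
Conditions: [(C5Me5)RhCl2]2 (4 mol%), AgSbF6 (16 mol%), Zn(OSO2CF3)2 (30 mol%), ClCH2CH2Cl, 100 °C
Reagents that add atoms: none
Why: trivalent-rhodium C–H activation/[4+2] annulation of the sulfoxonium ylide with the alkyne (loss of Me2SO) gives the 1-naphthol; metalation occurs at the ortho C–H remote from the methyl, and the aryl adds to the CH2-bearing alkyne carbon so the quaternary carbon ends next to the former ylide carbon.

**Step 7**
Reactants: 10 methyl 2-[4-hydroxy-7-methoxy-1-(2-methoxy-2-oxoethyl)-6-methylnaphthalen-2-yl]-2-methylpropanoate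
Product: 12 3,9-dihydroxy-6-methoxy-1,1,7-trimethylphenanthren-2(1H)-one, via 6-methoxy-1,1,7-trimethyl-2,3,9-tris(trimethylsilyloxy)-1,4-dihydrophenanthrene 11 (not isolated)
Conditions: Na, Me3SiCl, toluene, 110 °C; filter, concentrate; Cu(OAc)2·H2O (2.2 equiv), AcOH–MeOH–H2O, 50 °C
Reagents that add atoms: none
Why: Rühlmann acyloin condensation closes ring C as the bis-silyl enediol ether, and hydrolysis plus Cu(OAc)2 oxidation of the acyloin gives the 1,2-dione, which rests as the naphthalene-conjugated diosphenol.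

**Step 8**
Reactants: 1 o-cresol
Product: 13 4-bromo-2-methylphenol
Conditions: N-bromosuccinimide, MeCN, 0 °C
Reagents that add atoms: N-bromosuccinimide O=C1CCC(=O)N1Br
Why: electrophilic aromatic bromination para to the hydroxyl.

**Step 9**
Reactants: 13 4-bromo-2-methylphenol
Product: 14 1-(benzyloxy)-4-bromo-2-methylbenzene
Conditions: BnBr, K2CO3, DMF, rt
Reagents that add atoms: benzyl bromide BrCc1ccccc1
Why: Williamson benzylation; the benzyl group keeps this oxygen distinct from the naphthol oxygen that is methylated in step 15.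

**Step 10**
Reactants: 14 1-(benzyloxy)-4-bromo-2-methylbenzene
Product: 15 methyl 4-(benzyloxy)-3-methylbenzoate
Conditions: Pd(OAc)2 (2 mol%), 4,5-bis(diphenylphosphino)-9,9-dimethylxanthene (4 mol%), CO (1 atm), MeOH, Et3N, 70 °C
Reagents that add atoms: carbon monoxide [C-]#[O+]; methanol CO
Why: palladium-catalysed methoxycarbonylation of the aryl bromide.

**Step 11**
Reactants: 15 methyl 4-(benzyloxy)-3-methylbenzoate
Product: 16 1-[4-(benzyloxy)-3-methylphenyl]-2-(dimethyl(oxo)-λ6-sulfanylidene)ethan-1-one
Conditions: Me3S(O)I, KOtBu, THF, reflux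
Reagents that add atoms: trimethylsulfoxonium iodide C[S+](C)(C)=O.[I-]
Why: acylation of dimethylsulfoxonium methylide by the ester gives the stabilised β-keto sulfoxonium ylide.

**Step 12**
Reactants: 17 methyl pyruvate
Product: 18 methyl 2-hydroxy-2-methylbut-3-ynoate (racemic)
Conditions: HC≡CMgBr, THF, −78 °C; aq NH4Cl
Reagents that add atoms: ethynylmagnesium bromide C#C[Mg]Br
Why: Grignard addition to the ketone carbonyl, which is more electrophilic than the ester; the racemic carbinol centre is removed in steps 16 and 17.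

**Step 13**
Reactants: 18 methyl 2-hydroxy-2-methylbut-3-ynoate
Product: 19 dimethyl 2-hydroxy-2-methylhex-3-ynedioate (racemic)
Conditions: N2CHCO2Me, CuI (copper monoiodide, 5 mol%), MeCN, rt
Reagents that add atoms: methyl diazoacetate COC(=O)C=[N+]=[N-]
Why: copper-catalysed alkyne–diazoester coupling as in step 5, run without base so the free tertiary alcohol is tolerated.

**Step 14**
Reactants: 16 1-[4-(benzyloxy)-3-methylphenyl]-2-(dimethyl(oxo)-λ6-sulfanylidene)ethan-1-one; 19 dimethyl 2-hydroxy-2-methylhex-3-ynedioate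
Product: 20 methyl 2-[7-(benzyloxy)-4-hydroxy-1-(2-methoxy-2-oxoethyl)-6-methylnaphthalen-2-yl]-2-hydroxypropanoate (racemic)
Conditions: [(C5Me5)RhCl2]2 (4 mol%), AgSbF6 (16 mol%), Zn(OSO2CF3)2 (30 mol%), ClCH2CH2Cl, 100 °C
Reagents that add atoms: none
Why: the same rhodium-catalysed C–H activation/[4+2] annulation as in step 6; the bulky, hydroxyl-coordinating tertiary propargylic carbon is placed next to the former ylide carbon, which fixes the later C1′ methyl position.

**Step 15**
Reactants: 20 methyl 2-[7-(benzyloxy)-4-hydroxy-1-(2-methoxy-2-oxoethyl)-6-methylnaphthalen-2-yl]-2-hydroxypropanoate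
Product: 21 methyl 2-[7-(benzyloxy)-4-methoxy-1-(2-methoxy-2-oxoethyl)-6-methylnaphthalen-2-yl]-2-hydroxypropanoate (racemic)
Conditions: MeI, K2CO3, acetone, 50 °C
Reagents that add atoms: iodomethane CI
Why: Williamson O-methylation of the naphthoxide only; the tertiary alcohol is not deprotonated by carbonate.

**Step 16**
Reactants: 21 methyl 2-[7-(benzyloxy)-4-methoxy-1-(2-methoxy-2-oxoethyl)-6-methylnaphthalen-2-yl]-2-hydroxypropanoate
Product: 22 methyl 2-[7-hydroxy-4-methoxy-1-(2-methoxy-2-oxoethyl)-6-methylnaphthalen-2-yl]propanoate (racemic)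
Conditions: H2 (4 atm), Pd/C (10 wt% Pd on carbon), MeOH, H2SO4 (cat.), 50 °C
Reagents that add atoms: none
Why: catalytic hydrogenolysis cleaves the benzyl ether and, acid-assisted, the tertiary benzylic C–OH (as in the hydrogenolysis of aryl-lactic esters to 2-arylpropanoates); the new CH(Me) centre is racemic and becomes aromatic in step 17.

**Step 17**
Reactants: 22 methyl 2-[7-hydroxy-4-methoxy-1-(2-methoxy-2-oxoethyl)-6-methylnaphthalen-2-yl]propanoate
Product: 24 9-methoxy-1,7-dimethylphenanthrene-2,3,6-triol, via 9-methoxy-1,7-dimethyl-2,3,6-tris(trimethylsilyloxy)-1,4-dihydrophenanthrene 23 (not isolated)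
Conditions: Na, Me3SiCl, toluene, 110 °C; filter, concentrate; Cu(OAc)2·H2O (2.2 equiv), AcOH–MeOH–H2O, 50 °C
Reagents that add atoms: none
Why: Rühlmann acyloin condensation closes ring C, and Cu(OAc)2 oxidation to the 1,2-dione is followed by spontaneous tautomerisation to the aromatic catechol (phenanthrene formation).

**Step 18**
Reactants: 12 3,9-dihydroxy-6-methoxy-1,1,7-trimethylphenanthren-2(1H)-one; 24 9-methoxy-1,7-dimethylphenanthrene-2,3,6-triol
Product: 25 racemic spiroketal in which C3 of 9-hydroxy-6-methoxy-1,1,7-trimethyl-1,4-dihydrophenanthren-2(3H)-one is C2 of a 1,3-dioxole fused to C2′–C3′ of 6′-hydroxy-9′-methoxy-1′,7′-dimethylphenanthrene (O2′ and O3′ both on C3; C4 is CH2)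
Conditions: p-toluenesulfonic acid monohydrate (10 mol%), toluene/1,2-dimethoxyethane 5:1, reflux, 4 Å molecular sieves (Soxhlet)
Reagents that add atoms: none
Why: acid-catalysed dehydrative ketalisation of the less hindered C3 carbonyl of the dione tautomer by the catechol (the neopentyl C2 ketone stays free) gives the spiro-1,3-benzodioxole; the spiro centre is racemic and is erased in step 19.

**Step 19**
Reactants: 25 spiroketal
Product: 27 actephilol C, (3S,4S), via para-quinone methide 26 (not isolated)
Conditions: 2,3-dichloro-5,6-dicyano-1,4-benzoquinone (1.05 equiv), CH2Cl2, −40 °C; cold filtration; N-(trifluoromethanesulfonyl)-3,3′-bis(2,4,6-triisopropylphenyl)-1,1′-binaphthyl-2,2′-diyl phosphoramide (C51H57F3NO5PS, 10 mol%; enantiomer chosen for the 3S,4S product), MeOH (10 equiv), 4 Å molecular sieves, −40 → −20 °C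
Reagents that add atoms: methanol CO
Why: Proposed new method: the quinone takes hydride from the para-hydroxy-activated C4–H to give quinone methide 26, the chiral acid hydrogen-bonds its carbonyl and ion-pairs the developing cation while the less hindered ketal oxygen O3′ (ortho to H, not the one flanked by the C1′ methyl) shifts from C3 to one face of C4 (1,2-aryloxy shift, spiro-dioxole to fused 1,4-dioxane, setting C4), and MeOH then adds to the resulting 1,4-benzodioxan-2-ylium ion anti to the C4–O bond, which the C5–H bay interaction holds pseudo-axial, giving the cis-fused methyl ketal (setting C3); the closest known reactions are chiral phosphoric acid-catalysed 1,6-additions of oxygen nucleophiles to in situ para-quinone methides and the 1,2-chalcogen-shift ring expansions of 1,3-dithiolanes and 1,3-oxathiolanes to dihydro-1,4-dithiins and dihydro-1,4-oxathiins.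

## Compound list

1 | o-cresol | Cc1ccccc1O | starting material
2 | 2-methylanisole | COc1ccccc1C | intermediate
3 | 4-methoxy-3-methylbenzoyl chloride | COc1ccc(cc1C)C(=O)Cl | intermediate
4 | 2-(dimethyl(oxo)-λ6-sulfanylidene)-1-(4-methoxy-3-methylphenyl)ethan-1-one | COc1ccc(cc1C)C(=O)C=S(C)(C)=O | intermediate
5 | methyl isobutyrate | CC(C)C(=O)OC | starting material
6 | lithium enolate of methyl isobutyrate | COC(O[Li])=C(C)C | intermediate
7 | methyl 2,2-dimethyl-3-oxopropanoate | COC(=O)C(C)(C)C=O | intermediate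
8 | methyl 2,2-dimethylbut-3-ynoate | COC(=O)C(C)(C)C#C | intermediate
9 | dimethyl 2,2-dimethylhex-3-ynedioate | COC(=O)CC#CC(C)(C)C(=O)OC | intermediate
10 | methyl 2-[4-hydroxy-7-methoxy-1-(2-methoxy-2-oxoethyl)-6-methylnaphthalen-2-yl]-2-methylpropanoate | COC(=O)Cc1c(C(C)(C)C(=O)OC)cc(O)c2cc(C)c(OC)cc12 | intermediate
11 | 6-methoxy-1,1,7-trimethyl-2,3,9-tris(trimethylsilyloxy)-1,4-dihydrophenanthrene | COc1cc2c3c(cc(O[Si](C)(C)C)c2cc1C)C(C)(C)C(O[Si](C)(C)C)=C(O[Si](C)(C)C)C3 | intermediate
12 | 3,9-dihydroxy-6-methoxy-1,1,7-trimethylphenanthren-2(1H)-one (diosphenol form of the 2,3-dione) | COc1cc2c3c(cc(O)c2cc1C)C(C)(C)C(=O)C(O)=C3 | intermediate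
13 | 4-bromo-2-methylphenol | Cc1cc(Br)ccc1O | intermediate
14 | 1-(benzyloxy)-4-bromo-2-methylbenzene | Cc1cc(Br)ccc1OCc1ccccc1 | intermediate
15 | methyl 4-(benzyloxy)-3-methylbenzoate | COC(=O)c1ccc(OCc2ccccc2)c(C)c1 | intermediate
16 | 1-[4-(benzyloxy)-3-methylphenyl]-2-(dimethyl(oxo)-λ6-sulfanylidene)ethan-1-one | Cc1cc(ccc1OCc1ccccc1)C(=O)C=S(C)(C)=O | intermediate
17 | methyl pyruvate | CC(=O)C(=O)OC | starting material
18 | methyl 2-hydroxy-2-methylbut-3-ynoate (racemic) | COC(=O)C(C)(O)C#C | intermediate
19 | dimethyl 2-hydroxy-2-methylhex-3-ynedioate (racemic) | COC(=O)CC#CC(C)(O)C(=O)OC | intermediate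
20 | methyl 2-[7-(benzyloxy)-4-hydroxy-1-(2-methoxy-2-oxoethyl)-6-methylnaphthalen-2-yl]-2-hydroxypropanoate (racemic) | COC(=O)Cc1c(C(C)(O)C(=O)OC)cc(O)c2cc(C)c(OCc3ccccc3)cc12 | intermediate
21 | methyl 2-[7-(benzyloxy)-4-methoxy-1-(2-methoxy-2-oxoethyl)-6-methylnaphthalen-2-yl]-2-hydroxypropanoate (racemic) | COC(=O)Cc1c(C(C)(O)C(=O)OC)cc(OC)c2cc(C)c(OCc3ccccc3)cc12 | intermediate
22 | methyl 2-[7-hydroxy-4-methoxy-1-(2-methoxy-2-oxoethyl)-6-methylnaphthalen-2-yl]propanoate (racemic) | COC(=O)Cc1c(C(C)C(=O)OC)cc(OC)c2cc(C)c(O)cc12 | intermediate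
23 | 9-methoxy-1,7-dimethyl-2,3,6-tris(trimethylsilyloxy)-1,4-dihydrophenanthrene (racemic) | COc1cc2c(c3cc(O[Si](C)(C)C)c(C)cc13)CC(O[Si](C)(C)C)=C(O[Si](C)(C)C)C2C | intermediate
24 | 9-methoxy-1,7-dimethylphenanthrene-2,3,6-triol | Cc1c(O)c(O)cc2c1cc(OC)c1cc(C)c(O)cc21 | intermediate
25 | spiroketal of 12 (C3) with the C2′,C3′-catechol of 24 (racemic at the spiro carbon) | COc1cc2c3c(cc(O)c2cc1C)C(C)(C)C(=O)C4(C3)Oc5c(O4)cc6c(cc(OC)c7cc(C)c(O)cc76)c5C | intermediate
26 | para-quinone methide of 25 (C9=O, C10=C10a, C4a=C4–H; racemic at the spiro carbon) | COc1cc2c(cc1C)C(=O)C=C1C2=CC2(Oc3c(O2)cc4c(cc(OC)c5cc(C)c(O)cc54)c3C)C(=O)C1(C)C | intermediate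
27 | actephilol C, (3S,4S), cis-fused dioxane | COc1cc2c3c(cc(O)c2cc1C)C(C)(C)C(=O)[C@@]1(OC)Oc2c(cc4c(cc(OC)c5cc(C)c(O)cc54)c2C)O[C@@H]31 | target

## Step count and risks

Total step count: 19. Longest linear sequence: 10 steps (8, 9, 10, 11, 14, 15, 16, 17, 18, 19).

Steps most likely to fail:

**Step 14.** The free tertiary propargylic hydroxyl can divert the alkenyl-rhodium intermediate (β-hydroxide elimination to an allene) or lactonise onto the neighbouring ester. The fallback masks the carbinol so that regiocontrol rests on steric bulk alone. It sets out from 19: Et3SiCl and imidazole give dimethyl 2-methyl-2-(triethylsilyloxy)hex-3-ynedioate F1. Annulation of F1 with 16 under the step 14 conditions gives methyl 2-[7-(benzyloxy)-4-hydroxy-1-(2-methoxy-2-oxoethyl)-6-methylnaphthalen-2-yl]-2-(triethylsilyloxy)propanoate F2. MeI and K2CO3 give methyl 2-[7-(benzyloxy)-4-methoxy-1-(2-methoxy-2-oxoethyl)-6-methylnaphthalen-2-yl]-2-(triethylsilyloxy)propanoate F3, and Bu4NF buffered with AcOH removes the silyl group, coming back to the route at 21.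

**Step 18.** Dehydrative ketalisation of an enolised, hindered α-dione with a poorly soluble catechol may stall or give C-alkylation. The fallback replaces it by acetal exchange. It sets out from 12: HC(OMe)3, MeOH and catalytic p-toluenesulfonic acid give the methyl enol ether 9-hydroxy-3,6-dimethoxy-1,1,7-trimethylphenanthren-2(1H)-one F4. Exchange of F4 with 24 (pyridinium p-toluenesulfonate, toluene, 90 °C, MeOH distilled off) comes back at 25.

**Step 19 (proposed new step).** The uncertainties are which ketal oxygen migrates (O3′ wanted), the level of enantiocontrol, and over-oxidation of the free C6′ phenol by the quinone. The fallback uses known chemistry and bypasses the spiroketal. It sets out from 12 (through enol ether F4, prepared as above) and 24. Ag2CO3-mediated oxidative coupling in benzene–acetone, the classical route to 1,4-benzodioxane neolignans from a propenylphenol and a catechol, joins the catechol oxygen to C3 and closes the second phenol onto the C4 quinone methide. This gives the racemic cis-fused product, that is 27 together with its enantiomer ent-actephilol C F5. The regioisomer is removed on silica, and preparative HPLC on cellulose tris(3,5-dimethylphenylcarbamate) gives 27, where the fallback rejoins the route.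

## Further compounds

F1 | step 14 | dimethyl 2-methyl-2-(triethylsilyloxy)hex-3-ynedioate (racemic) | COC(=O)CC#CC(C)(O[Si](CC)(CC)CC)C(=O)OC
F2 | step 14 | methyl 2-[7-(benzyloxy)-4-hydroxy-1-(2-methoxy-2-oxoethyl)-6-methylnaphthalen-2-yl]-2-(triethylsilyloxy)propanoate (racemic) | COC(=O)Cc1c(C(C)(O[Si](CC)(CC)CC)C(=O)OC)cc(O)c2cc(C)c(OCc3ccccc3)cc12
F3 | step 14 | methyl 2-[7-(benzyloxy)-4-methoxy-1-(2-methoxy-2-oxoethyl)-6-methylnaphthalen-2-yl]-2-(triethylsilyloxy)propanoate (racemic) | COC(=O)Cc1c(C(C)(O[Si](CC)(CC)CC)C(=O)OC)cc(OC)c2cc(C)c(OCc3ccccc3)cc12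
F4 | step 18 | 9-hydroxy-3,6-dimethoxy-1,1,7-trimethylphenanthren-2(1H)-one | COc1cc2c3c(cc(O)c2cc1C)C(C)(C)C(=O)C(OC)=C3
F5 | step 19 | ent-actephilol C, (3R,4R) | COc1cc2c3c(cc(O)c2cc1C)C(C)(C)C(=O)[C@]1(OC)Oc2c(cc4c(cc(OC)c5cc(C)c(O)cc54)c2C)O[C@H]31
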